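Picture a one-step world: starting material turns into target, and the yield is the charge. This flask has side roads.

    starting material → target (k1 = 1.8 × 10⁻⁴ /s)
    intermediate A ⇌ intermediate B (K2 = 18, k2 = 1.0 × 10⁻⁴ /s)
    target ⇌ isomer of the product (K3 = 2.9, k3 = 1.6 × 10⁻⁴ /s)
    starting material + reagent ⇌ intermediate A (K4 = 120 /M, k4 = 0.026 /M/s)
    reagent ⇌ dormant form (K5 = 0.65, k5 = 3.7 × 10⁻⁴ /s)

| setting | theta | delta | alpha | epsilon |
|---|---|---|---|---|
| starting material | 0.010 M | 0.010 M | 0.010 M (fed, over 9.60 h) | 0.010 M |
| reagent | 0.0110 M | 0.0110 M | 0.0110 M | 0.0110 M |
| time | 12 h | 12 h | 12 h |  |
| remark | a closed flask charged with all of it at once and left for 12 h | plug flow through a tube for 12 h, no back-mixing | a stirred flask in which starting material is dosed at a steady rate over 9.60 h without added volume, worked up at 12 h | one stirred flow tank at steady state, fed with the mixture as stated, mean residence time 12 h |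

- the stated concentrations are those of everything mixed, before any reaction; amounts are the same in each set-up
- the feed brings no volume worth counting
- run time (theta): 12 h

- the set-up with the highest amount of target at the outlet or at the end, in percent of the starting material put in ("none" if the first two lie within 2 percentage points) (theta / delta / alpha / epsilon / none)
- amount of target at the outlet or at the end, in percent of the starting material put in, theta
- amount of target at the outlet or at the end, in percent of the starting material put in, delta
- amount of target at the outlet or at the end, in percent of the starting material put in, alpha
- amount of target at the outlet or at the end, in percent of the starting material put in, epsilon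

**My reckoning**

- **First instants, theta.** Watch the reagent. Its forward half-life to dormant form is 0.52 h, shorter than the 0.67 h of starting material by binding alone. So take free reagent at the dormant balance, 0.00667 M, and ignore what the intermediates hold.
- **Middle, theta.** Follow the fork. Intermediate A returns with constant 2.17 × 10⁻⁴ /s and moves on with 1.0 × 10⁻⁴ /s, so 31.6 % of it moves on. Binding then loses starting material to intermediate B with constant 5.47 × 10⁻⁵ /s, against 1.8 × 10⁻⁴ /s for the direct step.
- **Name the quantity.** The sidetrack share is the lost constant over the sum of both constants, a selectivity in the usual terms: 23.3 %.
- **End, theta.** Intermediate B leaves on a time of 50.0 h, longer than the run, so count it as parked. Target and isomer balance on a time of 1.29 h, shorter than the run, so target keeps 25.6 % of that pool.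
- **Theta and delta.** Multiply the unparked part by that pool share: 19.7 %. Delta is the same history along a tube, so it gets the same figure.
- **Epsilon.** Balance the isomer against the outflow. Target then keeps 32.9 % of the pool, which gives 25.2 %.
- **Alpha.** The last dose has 2.40 h, twice the pool's time. Expect alpha above theta; I set no figure, so the best stays open.

**The forecast**

- It gives 21.2 % for theta, 21.2 % for delta, 24 % for alpha and 23.5 % for epsilon, with best none.
- Its ground for the higher two: “some starting material reacts late and the target has not yet fully drained to the isomer”.
- It parks about 17% in intermediate B, less than my share. My theta is lower than its figure, and my epsilon higher.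

**The result**

- The flask gives 20.9 % for theta, 20.9 % for delta, 23.5 % for alpha and 23.6 % for epsilon. Best is none, since alpha and epsilon differ by less than 2 percentage points.
- In delta the direct step had 95 % of its turnover behind it at 6.00 h, with 2.50 % of the starting material left. Then target went from 23.1 % to 20.9 % while isomer rose from 52.9 % to 59.0 %, and intermediate B read 19.2 % and then 19.1 %, below the sidetrack share of 23.3 %.

**Second flask: delta with 0.044 M of reagent**

- Reckon free reagent at the dormant balance as before: 0.0267 M, so the lost constant reckons to 2.19 × 10⁻⁴ /s. The sidetrack share reckons to 54.9 %, and target to 11.5 %.
- The simulation gives 50.0 % in intermediate B and 12.6 % of target.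

Its constants belong to no real substance, and the outcome is calculated.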